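**Strategy.** The route rests on cutting the flavone between C2 of its pyranone ring (ring C) and C1' of its para-phenylene ring (ring B). The key step exploits the acidity of the C2–H of a 2-unsubstituted chromone, which sits next to ring oxygen O1 and is vinylogous to the C4 carbonyl. 5,7-Bis(benzyloxy)chromone is zincated at C2 and cross-coupled (Negishi) in the same flask with the aryl bromide of a fully assembled (2S)-flavanone diaryl ether, so the flavone appears without prefunctionalising the chromone. The bromide partner comes from 5,6-dihydroxy-7-methoxychromone by site-selective 6-O-arylation, 5-O-benzylation and Pd-catalysed asymmetric conjugate arylation; hydrogenolysis ends the route.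

Key step: step 7

Remark (assumption): 1, 5, 8 and 10 are taken as purchasable. The ligand antipode in step 5 is assigned by analogy and must be confirmed on the first run; the other antipode is used if the sense is reversed.

**Step 1**
Reactants: 1 1-(6-hydroxy-2,3,4-trimethoxyphenyl)ethan-1-one
Product: 3 5,6,7-trimethoxy-4H-chromen-4-one, via enaminone 2 (not isolated)
Conditions: DMF-DMA (3 equiv), toluene, 100 °C; evaporate; conc. HCl, CH2Cl2, 40 °C
Reagents that add atoms: N,N-dimethylformamide dimethyl acetal, COC(OC)N(C)C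
Why: Enaminone chromone annulation (condensation of the methyl ketone with the amide acetal, then acid-promoted addition–elimination of the ortho phenol with loss of dimethylamine); 1 has only one free hydroxyl, so O1 can only come from its 6-OH.

**Step 2**
Reactants: 3 5,6,7-trimethoxy-4H-chromen-4-one
Product: 4 5,6-dihydroxy-7-methoxy-4H-chromen-4-one
Conditions: anhydrous AlBr3 (3 equiv), MeCN, 0 °C to rt; then 2 M HCl, 60 °C; under argon
Reagents that add atoms: none
Why: Chelation-controlled Lewis-acid ether cleavage: aluminium bound to the C4 carbonyl cleaves the peri 5-OMe, the 5-O–Al unit then reaches the crowded 6-OMe through a five-membered aluminium catecholate, and the unchelated 7-OMe should survive, as is known for 5,6,7-trimethoxyflavones.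

**Step 3**
Reactants: 4 5,6-dihydroxy-7-methoxy-4H-chromen-4-one; 5 bis(4-bromophenyl)iodonium trifluoromethanesulfonate
Product: 6 6-(4-bromophenoxy)-5-hydroxy-7-methoxy-4H-chromen-4-one
Conditions: t-BuOK (1.0 equiv), THF, 0 °C, argon; then 5 (1.1 equiv), 40 °C
Reagents that add atoms: none
Why: Metal-free O-arylation of a phenoxide by a diaryliodonium salt (ligand coupling at iodine(III)); one equivalent of base should ionise only the non-chelated 6-OH, the 5-OH being held in the hydrogen bond to the C4 carbonyl, and the symmetric salt can transfer only a 4-bromophenyl group.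

**Step 4**
Reactants: 6 6-(4-bromophenoxy)-5-hydroxy-7-methoxy-4H-chromen-4-one
Product: 7 5-(benzyloxy)-6-(4-bromophenoxy)-7-methoxy-4H-chromen-4-one
Conditions: BnBr (1.5 equiv), K2CO3, cat. TBAI, amine-free DMF, 60 °C
Reagents that add atoms: benzyl bromide, BrCc1ccccc1
Why: Williamson ether synthesis on the only remaining (chelated) hydroxyl, which should alkylate under mildly forcing carbonate conditions and which removes the acidic proton before the organometallic steps.

**Step 5**
Reactants: 7 5-(benzyloxy)-6-(4-bromophenoxy)-7-methoxy-4H-chromen-4-one; 8 [4-(benzyloxy)phenyl]boronic acid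
Product: 9 (2S)-5-(benzyloxy)-2-[4-(benzyloxy)phenyl]-6-(4-bromophenoxy)-7-methoxy-2,3-dihydro-4H-chromen-4-one
Conditions: Pd(OCOCF3)2 (10 mol%), (R)-t-BuPyOx (12 mol%), NH4PF6 (30 mol%), H2O (5 equiv), 8 (2 equiv), ClCH2CH2Cl, 60 °C
Reagents that add atoms: none
Why: Pd(II)/pyridine-oxazoline-catalysed asymmetric conjugate addition of an arylboronic acid to a chromone (transmetalation, enantio-determining insertion of C2=C3 into Ar–Pd, protonation of the Pd enolate by water), in which the chiral ligand controls the face: aryl delivery to the Re face of C2 (O1 > C3 > H) gives (2S), the (R)-ligand being chosen by analogy with the sense known for cyclic enones, and the Pd(II) cycle should leave the aryl bromide untouched.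

**Step 6**
Reactants: 10 5,7-dihydroxy-4H-chromen-4-one
Product: 11 5,7-bis(benzyloxy)-4H-chromen-4-one
Conditions: BnBr (2.5 equiv), K2CO3 (3 equiv), cat. KI, amine-free DMF, 60 °C
Reagents that add atoms: benzyl bromide, BrCc1ccccc1
Why: Double Williamson ether synthesis; the acidic 7-OH reacts first and the chelated 5-OH follows on warming with excess halide.

**Step 7**
Reactants: 11 5,7-bis(benzyloxy)-4H-chromen-4-one; 9 (2S)-5-(benzyloxy)-2-[4-(benzyloxy)phenyl]-6-(4-bromophenoxy)-7-methoxy-2,3-dihydro-4H-chromen-4-one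
Product: 13 (2S)-5-(benzyloxy)-2-[4-(benzyloxy)phenyl]-6-{4-[5,7-bis(benzyloxy)-4-oxo-4H-chromen-2-yl]phenoxy}-7-methoxy-2,3-dihydro-4H-chromen-4-one, via chromonylzinc chloride 12 (not isolated)
Conditions: 11 (1.6 equiv), TMPZnCl·LiCl (1.4 equiv, no added MgCl2 or BF3), THF, –20 °C to rt (site checked on an aliquot by I2 quench); then 9 (1.0 equiv), Pd(OAc)2 (4 mol%), SPhos (8 mol%), THF, 50 °C
Reagents that add atoms: none
Why: TMPZnCl·LiCl should remove the most acidic sp2 proton of 11, the C2–H next to ring oxygen O1 at the β-terminus of the vinylogous ester, to give the stable 2-chromonylzinc chloride 12; Pd(0)/SPhos then inserts into the C–Br bond of 9, and transmetalation from zinc and reductive elimination create the C2–C1' bond of the flavone. The closest known reaction type is the amide-base zincation of chromones at C2 followed by Negishi cross-coupling to 2-arylchromones. No ring is closed and no stereocenter is formed; the (2S) center of 9 is only carried through. The selectivities needed are C2 over C3 metalation (carbonyl-directed C3 attack is not expected without an added Lewis acid and is hindered by the peri 5-OBn group), coupling at C–Br without addition to or enolisation of the C4 ketone of 9, and retention of the base-labile C2 configuration. These are secured by the mild, non-nucleophilic organozinc, by using less amide base than 11 so that none remains when 9 is added, and by the base-free coupling at moderate temperature.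

**Step 8**
Reactants: 13 (2S)-5-(benzyloxy)-2-[4-(benzyloxy)phenyl]-6-{4-[5,7-bis(benzyloxy)-4-oxo-4H-chromen-2-yl]phenoxy}-7-methoxy-2,3-dihydro-4H-chromen-4-one
Product: 14 (2S)-6-[4-(5,7-dihydroxy-4-oxo-4H-chromen-2-yl)phenoxy]-5-hydroxy-2-(4-hydroxyphenyl)-7-methoxy-2,3-dihydro-4H-chromen-4-one (CNP0269971.1)
Conditions: H2 (1 atm), 10% Pd/C, EtOAc/MeOH, rt, stopped at full debenzylation
Reagents that add atoms: none
Why: Heterogeneous hydrogenolysis of the four benzyl ethers under neutral conditions should be faster than reduction of the flavone C2=C3 bond or hydrogenolysis of the benzylic C2–O1 bond of the flavanone, and it cannot epimerise C2.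

**Compound list**
1 | 1-(6-hydroxy-2,3,4-trimethoxyphenyl)ethan-1-one | CC(=O)c1c(O)cc(OC)c(OC)c1OC | starting material
2 | (E)-3-(dimethylamino)-1-(6-hydroxy-2,3,4-trimethoxyphenyl)prop-2-en-1-one | CN(C)/C=C/C(=O)c1c(O)cc(OC)c(OC)c1OC | intermediate
3 | 5,6,7-trimethoxy-4H-chromen-4-one | COc1cc2occc(=O)c2c(OC)c1OC | intermediate
4 | 5,6-dihydroxy-7-methoxy-4H-chromen-4-one | COc1cc2occc(=O)c2c(O)c1O | intermediate
5 | bis(4-bromophenyl)iodonium trifluoromethanesulfonate | Brc1ccc([I+]c2ccc(Br)cc2)cc1.[O-]S(=O)(=O)C(F)(F)F | starting material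
6 | 6-(4-bromophenoxy)-5-hydroxy-7-methoxy-4H-chromen-4-one | COc1cc2occc(=O)c2c(O)c1Oc1ccc(Br)cc1 | intermediate
7 | 5-(benzyloxy)-6-(4-bromophenoxy)-7-methoxy-4H-chromen-4-one | COc1cc2occc(=O)c2c(OCc3ccccc3)c1Oc1ccc(Br)cc1 | intermediate
8 | [4-(benzyloxy)phenyl]boronic acid | OB(O)c1ccc(OCc2ccccc2)cc1 | starting material
9 | (2S)-5-(benzyloxy)-2-[4-(benzyloxy)phenyl]-6-(4-bromophenoxy)-7-methoxy-2,3-dihydro-4H-chromen-4-one | COc1cc2c(c(OCc3ccccc3)c1Oc1ccc(Br)cc1)C(=O)C[C@@H](c1ccc(OCc3ccccc3)cc1)O2 | intermediate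
10 | 5,7-dihydroxy-4H-chromen-4-one | O=c1ccoc2cc(O)cc(O)c12 | starting material
11 | 5,7-bis(benzyloxy)-4H-chromen-4-one | O=c1ccoc2cc(OCc3ccccc3)cc(OCc3ccccc3)c12 | intermediate
12 | [5,7-bis(benzyloxy)-4-oxo-4H-chromen-2-yl]zinc chloride | Cl[Zn]c1cc(=O)c2c(OCc3ccccc3)cc(OCc3ccccc3)cc2o1 | intermediate
13 | (2S)-5-(benzyloxy)-2-[4-(benzyloxy)phenyl]-6-{4-[5,7-bis(benzyloxy)-4-oxo-4H-chromen-2-yl]phenoxy}-7-methoxy-2,3-dihydro-4H-chromen-4-one | COc1cc2c(c(OCc3ccccc3)c1Oc1ccc(-c3cc(=O)c4c(OCc5ccccc5)cc(OCc5ccccc5)cc4o3)cc1)C(=O)C[C@@H](c1ccc(OCc3ccccc3)cc1)O2 | intermediate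
14 | (2S)-6-[4-(5,7-dihydroxy-4-oxo-4H-chromen-2-yl)phenoxy]-5-hydroxy-2-(4-hydroxyphenyl)-7-methoxy-2,3-dihydro-4H-chromen-4-one | COc1cc2c(c(O)c1Oc1ccc(-c3cc(=O)c4c(O)cc(O)cc4o3)cc1)C(=O)C[C@@H](c1ccc(O)cc1)O2 | target

**Total step count:** 8
**Longest linear sequence:** 7 (steps 1, 2, 3, 4, 5, 7, 8)

**Steps most likely to fail**

Step 7. Transmetalation of the electron-poor chromonylzinc may be too slow, so that protodezincation or homocoupling wins. Residual amide base may also enolise the flavanone and open its ring, eroding the C2 configuration. The fallback forms the same bond with reversed polarity as a Suzuki–Miyaura coupling; it sets out from 9 and 11 and comes back at 13. Compound 9 would be converted by Miyaura borylation (B2pin2, Pd(dppf)Cl2, KOAc, dioxane, 80 °C) into (2S)-5-(benzyloxy)-2-[4-(benzyloxy)phenyl]-7-methoxy-6-[4-(4,4,5,5-tetramethyl-1,3,2-dioxaborolan-2-yl)phenoxy]-2,3-dihydro-4H-chromen-4-one F1. Compound 11 would be zincated as in step 7 (12) and quenched with iodine to give 5,7-bis(benzyloxy)-2-iodo-4H-chromen-4-one F2. Coupling of F1 with F2 (Pd(dppf)Cl2, CsF, anhydrous dioxane, 60 °C) should give 13.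

Step 5. Insertion into the electron-rich, peri-substituted chromone may be slow enough for protodeboronation to dominate, and facial selectivity may be insufficient or reversed. The fallback replaces catalyst control by a kinetic resolution; it sets out from 7 (with 8) and comes back at 9. Achiral conjugate addition (Pd(OCOCF3)2, 2,2'-bipyridine, H2O, ClCH2CH2Cl, 60–80 °C) would give racemic 5-(benzyloxy)-2-[4-(benzyloxy)phenyl]-6-(4-bromophenoxy)-7-methoxy-2,3-dihydro-4H-chromen-4-one F3. Asymmetric transfer hydrogenation (RuCl[(R,R)-TsDPEN](p-cymene), HCO2H/Et3N, EtOAc, rt, stopped near half conversion) is expected, by the usual aryl ketone model and the cis-selective hydride delivery, to consume the (2R)-ketone as (2R,4R)-5-(benzyloxy)-2-[4-(benzyloxy)phenyl]-6-(4-bromophenoxy)-7-methoxy-3,4-dihydro-2H-chromen-4-ol F4. Unreacted 9 would be separated by chromatography.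

Step 3. Arylation may occur at the wrong hydroxyl or twice, the electron-rich catechol monoanion may be oxidised by the iodine(III) reagent, and the preceding demethylation may stop short or go too far. The fallback builds the diaryl ether before the A-ring is elaborated, so that neither selectivity is needed; it sets out from 5 and comes back at 6, bypassing steps 1–3. 4-Hydroxy-3,5-dimethoxybenzaldehyde (syringaldehyde) F5 would be arylated with 5 (t-BuOK, THF, 40 °C) to 4-(4-bromophenoxy)-3,5-dimethoxybenzaldehyde F6. Dakin-type Baeyer–Villiger oxidation (mCPBA, CH2Cl2) would give 4-(4-bromophenoxy)-3,5-dimethoxyphenyl formate F7, and methanolysis (K2CO3, MeOH) would give 4-(4-bromophenoxy)-3,5-dimethoxyphenol F8. Ortho-acetylation (Ac2O, BF3·OEt2, 80 °C, O-acylation then Fries shift) would give 1-[3-(4-bromophenoxy)-6-hydroxy-2,4-dimethoxyphenyl]ethan-1-one F9. DMF-DMA would give (E)-1-[3-(4-bromophenoxy)-6-hydroxy-2,4-dimethoxyphenyl]-3-(dimethylamino)prop-2-en-1-one F10, which HCl would close to 6-(4-bromophenoxy)-5,7-dimethoxy-4H-chromen-4-one F11. BCl3 (CH2Cl2, –78 to 0 °C) should cleave only the peri 5-OMe to give 6.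

**Further compounds**
F1 | step 7 | (2S)-5-(benzyloxy)-2-[4-(benzyloxy)phenyl]-7-methoxy-6-[4-(4,4,5,5-tetramethyl-1,3,2-dioxaborolan-2-yl)phenoxy]-2,3-dihydro-4H-chromen-4-one | COc1cc2c(c(OCc3ccccc3)c1Oc1ccc(B3OC(C)(C)C(C)(C)O3)cc1)C(=O)C[C@@H](c1ccc(OCc3ccccc3)cc1)O2
F2 | step 7 | 5,7-bis(benzyloxy)-2-iodo-4H-chromen-4-one | Ic1cc(=O)c2c(OCc3ccccc3)cc(OCc3ccccc3)cc2o1
F3 | step 5 | racemic 5-(benzyloxy)-2-[4-(benzyloxy)phenyl]-6-(4-bromophenoxy)-7-methoxy-2,3-dihydro-4H-chromen-4-one | COc1cc2c(c(OCc3ccccc3)c1Oc1ccc(Br)cc1)C(=O)CC(c1ccc(OCc3ccccc3)cc1)O2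
F4 | step 5 | (2R,4R)-5-(benzyloxy)-2-[4-(benzyloxy)phenyl]-6-(4-bromophenoxy)-7-methoxy-3,4-dihydro-2H-chromen-4-ol | COc1cc2c(c(OCc3ccccc3)c1Oc1ccc(Br)cc1)[C@H](O)C[C@H](c1ccc(OCc3ccccc3)cc1)O2
F5 | step 3 | 4-hydroxy-3,5-dimethoxybenzaldehyde | COc1cc(C=O)cc(OC)c1O
F6 | step 3 | 4-(4-bromophenoxy)-3,5-dimethoxybenzaldehyde | COc1cc(C=O)cc(OC)c1Oc1ccc(Br)cc1
F7 | step 3 | 4-(4-bromophenoxy)-3,5-dimethoxyphenyl formate | COc1cc(OC=O)cc(OC)c1Oc1ccc(Br)cc1
F8 | step 3 | 4-(4-bromophenoxy)-3,5-dimethoxyphenol | COc1cc(O)cc(OC)c1Oc1ccc(Br)cc1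
F9 | step 3 | 1-[3-(4-bromophenoxy)-6-hydroxy-2,4-dimethoxyphenyl]ethan-1-one | CC(=O)c1c(O)cc(OC)c(Oc2ccc(Br)cc2)c1OC
F10 | step 3 | (E)-1-[3-(4-bromophenoxy)-6-hydroxy-2,4-dimethoxyphenyl]-3-(dimethylamino)prop-2-en-1-one | CN(C)/C=C/C(=O)c1c(O)cc(OC)c(Oc2ccc(Br)cc2)c1OC
F11 | step 3 | 6-(4-bromophenoxy)-5,7-dimethoxy-4H-chromen-4-one | COc1cc2occc(=O)c2c(OC)c1Oc1ccc(Br)cc1
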